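**Retrosynthetic overview**
1. The last step is global MOM removal. Before it, the flavanonol C2–aryl (ring B) bond is made by a rhodium-catalysed asymmetric arylboron–chromone coupling that joins the two halves and sets C2 and, by protonation, the cis C3.
2. The boronate half comes from Miyaura borylation of an aryl bromide on the all-trans cyclohexene. The cyclohexene ring is formed by an exo-selective chiral-borate Diels–Alder of a 2'-hydroxychalcone with a 1-aryl-3-methylbutadiene.
3. The chalcone comes from a Claisen–Schmidt condensation of a resorcinol-derived acetophenone and aldehyde. The diene comes from an iodide-selective Heck reaction with 2-methylbut-3-en-2-ol, then dehydration.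
4. The chromone half is closed on the same acetophenone with an amide acetal; C3 is then oxygenated by epoxidation and rearrangement.
5. Ring order: pyranone and cyclohexene are built in separate branches; the two ring C stereocentres are created last, at the union.

Assumption: the 2,3-cis (2S,3R) flavanonol and the all-trans (1R,2R,6S) cyclohexene are taken exactly as written in the SMILES, and the ligand antipode named in step 15 is assumed to give this sense (the mirror-image ligand is used if the observed sense is opposite); in step 10 the sense of induction is to be established on the first run.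

**Route**

Step 1
Reactants: 1 resorcinol; 2 acetic acid
Product: 3 1-(2,4-dihydroxyphenyl)ethan-1-one
Conditions: ZnCl2 (1.2 equiv), AcOH (neat), 140 °C
Reagents that add atoms: none
Why: Nencki-type Friedel–Crafts C-acylation at the doubly activated 4-position of resorcinol; no stereocentre.

Step 2
Reactants: 3 1-(2,4-dihydroxyphenyl)ethan-1-one
Product: 4 1-[2-hydroxy-4-(methoxymethoxy)phenyl]ethan-1-one
Conditions: MOMCl (1.1 equiv), K2CO3, acetone, 0 °C to rt
Reagents that add atoms: chloromethyl methyl ether (MOMCl), COCCl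
Why: Williamson-type O-alkylation; the 2-OH is held in a hydrogen bond to the ketone, so only the 4-OH reacts.

Step 3
Reactants: 1 resorcinol
Product: 6 2,4-dihydroxybenzaldehyde, via Vilsmeier iminium chloride 5 (not isolated)
Conditions: POCl3, DMF, MeCN, −15 °C to rt; then H2O, 50 °C
Reagents that add atoms: N,N-dimethylformamide, CN(C)C=O; water, O
Why: Vilsmeier–Haack formylation at the position ortho/para to the two hydroxyls, then hydrolysis of the iminium salt.

Step 4
Reactants: 6 2,4-dihydroxybenzaldehyde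
Product: 7 2,4-bis(methoxymethoxy)benzaldehyde
Conditions: MOMCl (2.6 equiv), K2CO3, acetone, reflux
Reagents that add atoms: chloromethyl methyl ether (MOMCl), COCCl
Why: exhaustive Williamson-type O-alkylation; excess reagent and heat also cap the chelated 2-OH.

Step 5
Reactants: 4 1-[2-hydroxy-4-(methoxymethoxy)phenyl]ethan-1-one; 7 2,4-bis(methoxymethoxy)benzaldehyde
Product: 8 (E)-3-[2,4-bis(methoxymethoxy)phenyl]-1-[2-hydroxy-4-(methoxymethoxy)phenyl]prop-2-en-1-one
Conditions: KOH (aq), EtOH, 0 °C to rt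
Reagents that add atoms: none
Why: Claisen–Schmidt aldol condensation; E1cB dehydration gives the E-enone, and MOM ethers are base-stable.

Step 6
Reactants: 9 2-bromophenol
Product: 10 2-bromo-4-iodophenol
Conditions: NIS (1.05 equiv), p-TsOH·H2O (10 mol%), MeCN, rt
Reagents that add atoms: N-iodosuccinimide, O=C1CCC(=O)N1I
Why: electrophilic aromatic iodination, directed para to the hydroxyl.

Step 7
Reactants: 10 2-bromo-4-iodophenol
Product: 11 2-bromo-4-iodo-1-(methoxymethoxy)benzene
Conditions: MOMCl, i-Pr2NEt, CH2Cl2, 0 °C to rt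
Reagents that add atoms: chloromethyl methyl ether (MOMCl), COCCl
Why: O-alkylation of the phenol to its MOM acetal.

Step 8
Reactants: 11 2-bromo-4-iodo-1-(methoxymethoxy)benzene; 12 2-methylbut-3-en-2-ol
Product: 13 (E)-4-[3-bromo-4-(methoxymethoxy)phenyl]-2-methylbut-3-en-2-ol
Conditions: Pd(OAc)2 (3 mol%), Et3N, DMF, 80 °C (no phosphine)
Reagents that add atoms: none
Why: Mizoroki–Heck coupling; phosphine-free zerovalent palladium inserts into C–I but not C–Br, and syn β-hydride elimination gives the E-alkene.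

Step 9
Reactants: 13 (E)-4-[3-bromo-4-(methoxymethoxy)phenyl]-2-methylbut-3-en-2-ol
Product: 15 2-bromo-1-(methoxymethoxy)-4-[(1E)-3-methylbuta-1,3-dien-1-yl]benzene, via tertiary mesylate 14 (not isolated)
Conditions: MsCl, Et3N (4 equiv), CH2Cl2, 0 °C to rt
Reagents that add atoms: none
Why: sulfonylation of the tertiary allylic alcohol, then E1/E2 elimination toward a methyl group gives the conjugated diene with the E-styrenyl bond untouched.

Step 10
Reactants: 8 the chalcone; 15 the diene (1.5 equiv)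
Product: 16 [(1R,2R,6S)-2-[3-bromo-4-(methoxymethoxy)phenyl]-6-[2,4-bis(methoxymethoxy)phenyl]-4-methylcyclohex-3-en-1-yl][2-hydroxy-4-(methoxymethoxy)phenyl]methanone
Conditions: B(OPh)3 (20 mol%), VANOL [3,3'-diphenyl-2,2'-binaphthalene-1,1'-diol] (20 mol%, the antipode that gives 1R,2R,6S), 4 Å MS, PhCF3, 40 °C; silica separation from the minor endo isomer
Reagents that add atoms: none
Why: chiral-borate-catalysed Diels–Alder reaction in which boron binds the 2'-hydroxy ketone in two-point fashion; "ortho" regiochemistry and exo approach give the all-trans adduct, the E-enone fixes the C1/C6 trans relation, and the VANOL pocket selects the enone face, setting C1, C2 and C6 together.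

Step 11
Reactants: 16 the aryl bromide
Product: 17 [(1R,2R,6S)-6-[2,4-bis(methoxymethoxy)phenyl]-2-[4-(methoxymethoxy)-3-(4,4,5,5-tetramethyl-1,3,2-dioxaborolan-2-yl)phenyl]-4-methylcyclohex-3-en-1-yl][2-hydroxy-4-(methoxymethoxy)phenyl]methanone
Conditions: Pd(dppf)Cl2 (5 mol%), B2pin2 (1.5 equiv), KOAc (3 equiv), 1,4-dioxane, 85 °C
Reagents that add atoms: bis(pinacolato)diboron, CC1(C)OB(OC1(C)C)B1OC(C)(C)C(C)(C)O1
Why: Miyaura borylation; KOAc is too weak to epimerise the all-trans ketone (already the most stable arrangement) or to trigger Suzuki homocoupling.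

Step 12
Reactants: 4 1-[2-hydroxy-4-(methoxymethoxy)phenyl]ethan-1-one
Product: 19 7-(methoxymethoxy)-4H-chromen-4-one, via enaminone 18 (not isolated)
Conditions: Me2NCH(OMe)2 (1.5 equiv), toluene, 90 °C; then AcOH, 50 °C
Reagents that add atoms: N,N-dimethylformamide dimethyl acetal, COC(OC)N(C)C
Why: condensation of the methyl ketone with the amide acetal gives the enaminone, and acid-promoted oxa-Michael addition of the phenol with loss of dimethylamine closes the pyranone ring.

Step 13
Reactants: 19 7-(methoxymethoxy)-4H-chromen-4-one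
Product: 21 3-hydroxy-7-(methoxymethoxy)-4H-chromen-4-one, via epoxychromanone 20 (not isolated)
Conditions: DMDO (acetone solution, 1.5 equiv), CH2Cl2, 0 °C to rt; concentrate; then p-TsOH·H2O (5 mol%), CH2Cl2, rt
Reagents that add atoms: dimethyldioxirane, CC1(C)OO1
Why: electrophilic epoxidation of the enol-ether C2=C3 bond, then acid-catalysed opening at the acetal-like C2 and loss of H-3 gives the 3-hydroxychromone.

Step 14
Reactants: 21 3-hydroxy-7-(methoxymethoxy)-4H-chromen-4-one
Product: 22 3,7-bis(methoxymethoxy)-4H-chromen-4-one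
Conditions: MOMCl, i-Pr2NEt, CH2Cl2, 0 °C to rt
Reagents that add atoms: chloromethyl methyl ether (MOMCl), COCCl
Why: O-alkylation of the acidic enolic 3-OH.

Step 15
Reactants: 17 the aryl boronate; 22 3,7-bis(methoxymethoxy)-4H-chromen-4-one (2 equiv)
Product: 23 [(1R,2R,6S)-6-[2,4-bis(methoxymethoxy)phenyl]-2-{3-[(2S,3R)-3,7-bis(methoxymethoxy)-4-oxo-3,4-dihydro-2H-chromen-2-yl]-4-(methoxymethoxy)phenyl}-4-methylcyclohex-3-en-1-yl][2-hydroxy-4-(methoxymethoxy)phenyl]methanone
Conditions: [RhCl(C2H4)2]2 (2.5 mol%), (R,R)-Ph-bod [(1R,4R)-2,5-diphenylbicyclo[2.2.2]octa-2,5-diene] (5.5 mol%), KOH (6 mol%), 1,4-dioxane/H2O 10:1, 40 °C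
Reagents that add atoms: none
Why: Proposed new method: a monovalent-rhodium/chiral-diene 1,4-arylation of a 3-alkoxychromone with protonation-controlled C3 configuration; the aryl–Bpin transmetalates to Rh–OH, the aryl–rhodium carbometalates C2=C3 with aryl delivery to the unsubstituted C2 on the enantioface chosen by the diene (sets 2S), and the oxa-π-allyl rhodium enolate is protonated by water at C3 anti to the new C2 aryl, which sits pseudo-axial to avoid A(1,2) strain with the 3-alkoxy group, so H-3 ends trans to the aryl and the OMOM cis (sets 3R; near-neutral conditions prevent equilibration to trans); the closest known reaction types are the Hayashi–Miyaura asymmetric 1,4-addition of arylboron reagents to 3-unsubstituted chromones and to 1-nitrocyclohexene, where kinetic protonation also gives the cis product.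

Step 16
Reactants: 23 the hexa-MOM ether
Product: 24 [(1R,2R,6S)-6-(2,4-dihydroxyphenyl)-2-{3-[(2S,3R)-3,7-dihydroxy-4-oxo-3,4-dihydro-2H-chromen-2-yl]-4-hydroxyphenyl}-4-methylcyclohex-3-en-1-yl](2,4-dihydroxyphenyl)methanone
Conditions: conc. aq. HCl (to 1 M), MeOH/THF 3:1, 35 °C
Reagents that add atoms: none
Why: acid-catalysed transacetalisation of all six MOM acetals to methanol; acid is chosen because cis-dihydroflavonols epimerise through base-promoted ring opening or enolisation, not under mild acid.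

**Compound list**

1 | resorcinol | Oc1cccc(O)c1 | starting material
2 | acetic acid | CC(=O)O | starting material
3 | 1-(2,4-dihydroxyphenyl)ethan-1-one | CC(=O)c1ccc(O)cc1O | intermediate
4 | 1-[2-hydroxy-4-(methoxymethoxy)phenyl]ethan-1-one | CC(=O)c1ccc(OCOC)cc1O | intermediate
5 | N-[(2,4-dihydroxyphenyl)methylidene]-N-methylmethanaminium chloride | C[N+](C)=Cc1ccc(O)cc1O.[Cl-] | intermediate (not isolated)
6 | 2,4-dihydroxybenzaldehyde | O=Cc1ccc(O)cc1O | intermediate
7 | 2,4-bis(methoxymethoxy)benzaldehyde | O=Cc1ccc(OCOC)cc1OCOC | intermediate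
8 | (E)-3-[2,4-bis(methoxymethoxy)phenyl]-1-[2-hydroxy-4-(methoxymethoxy)phenyl]prop-2-en-1-one | COCOc1ccc(/C=C/C(=O)c2ccc(OCOC)cc2O)c(OCOC)c1 | intermediate
9 | 2-bromophenol | Oc1ccccc1Br | starting material
10 | 2-bromo-4-iodophenol | Oc1ccc(I)cc1Br | intermediate
11 | 2-bromo-4-iodo-1-(methoxymethoxy)benzene | COCOc1ccc(I)cc1Br | intermediate
12 | 2-methylbut-3-en-2-ol | CC(C)(O)C=C | starting material
13 | (E)-4-[3-bromo-4-(methoxymethoxy)phenyl]-2-methylbut-3-en-2-ol | CC(C)(O)/C=C/c1ccc(OCOC)c(Br)c1 | intermediate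
14 | (E)-4-[3-bromo-4-(methoxymethoxy)phenyl]-2-methylbut-3-en-2-yl methanesulfonate | CC(C)(OS(C)(=O)=O)/C=C/c1ccc(OCOC)c(Br)c1 | intermediate (not isolated)
15 | 2-bromo-1-(methoxymethoxy)-4-[(1E)-3-methylbuta-1,3-dien-1-yl]benzene | CC(=C)/C=C/c1ccc(OCOC)c(Br)c1 | intermediate
16 | [(1R,2R,6S)-2-[3-bromo-4-(methoxymethoxy)phenyl]-6-[2,4-bis(methoxymethoxy)phenyl]-4-methylcyclohex-3-en-1-yl][2-hydroxy-4-(methoxymethoxy)phenyl]methanone | CC1=C[C@@H](c2ccc(OCOC)c(Br)c2)[C@H](C(=O)c2ccc(OCOC)cc2O)[C@@H](c2ccc(OCOC)cc2OCOC)C1 | intermediate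
17 | [(1R,2R,6S)-6-[2,4-bis(methoxymethoxy)phenyl]-2-[4-(methoxymethoxy)-3-(4,4,5,5-tetramethyl-1,3,2-dioxaborolan-2-yl)phenyl]-4-methylcyclohex-3-en-1-yl][2-hydroxy-4-(methoxymethoxy)phenyl]methanone | CC1=C[C@@H](c2ccc(OCOC)c(B3OC(C)(C)C(C)(C)O3)c2)[C@H](C(=O)c2ccc(OCOC)cc2O)[C@@H](c2ccc(OCOC)cc2OCOC)C1 | intermediate
18 | (E)-3-(dimethylamino)-1-[2-hydroxy-4-(methoxymethoxy)phenyl]prop-2-en-1-one | CN(C)/C=C/C(=O)c1ccc(OCOC)cc1O | intermediate (not isolated)
19 | 7-(methoxymethoxy)-4H-chromen-4-one | O=c1ccoc2cc(OCOC)ccc12 | intermediate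
20 | 2,3-epoxy-7-(methoxymethoxy)chroman-4-one (racemic) | O=C1c2ccc(OCOC)cc2OC2OC12 | intermediate (not isolated)
21 | 3-hydroxy-7-(methoxymethoxy)-4H-chromen-4-one | O=c1c(O)coc2cc(OCOC)ccc12 | intermediate
22 | 3,7-bis(methoxymethoxy)-4H-chromen-4-one | O=c1c(OCOC)coc2cc(OCOC)ccc12 | intermediate
23 | [(1R,2R,6S)-6-[2,4-bis(methoxymethoxy)phenyl]-2-{3-[(2S,3R)-3,7-bis(methoxymethoxy)-4-oxo-3,4-dihydro-2H-chromen-2-yl]-4-(methoxymethoxy)phenyl}-4-methylcyclohex-3-en-1-yl][2-hydroxy-4-(methoxymethoxy)phenyl]methanone | CC1=C[C@@H](c2ccc(OCOC)c([C@@H]3Oc4cc(OCOC)ccc4C(=O)[C@@H]3OCOC)c2)[C@H](C(=O)c2ccc(OCOC)cc2O)[C@@H](c2ccc(OCOC)cc2OCOC)C1 | intermediate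
24 | [(1R,2R,6S)-6-(2,4-dihydroxyphenyl)-2-{3-[(2S,3R)-3,7-dihydroxy-4-oxo-3,4-dihydro-2H-chromen-2-yl]-4-hydroxyphenyl}-4-methylcyclohex-3-en-1-yl](2,4-dihydroxyphenyl)methanone | CC1=C[C@@H](c2ccc(O)c([C@@H]3Oc4cc(O)ccc4C(=O)[C@@H]3O)c2)[C@H](C(=O)c2ccc(O)cc2O)[C@@H](c2ccc(O)cc2O)C1 | target

**Step count**

Total steps: 16. Longest linear sequence: 8 (steps 6, 7, 8, 9, 10, 11, 15, 16, from 2-bromophenol).

**Steps most likely to fail, with fallbacks**

Step 15 (the proposed new coupling). The 3-alkoxy group makes the chromone a weaker, more hindered acceptor, so protodeboronation of 17 may win, and the cis product may leak to trans. The fallback uses known chemistry, sets out from 17 and 19 and comes back at 24. Boronate 17 is added to the 3-unsubstituted chromone 19 under the established [RhCl(C2H4)2]2/chiral-diene asymmetric 1,4-arylation, giving the (2R)-flavanone analogue of 23 that lacks the 3-oxygen F1. A Moriarty oxidation (PhI(OAc)2, KOH, MeOH, 0 °C) then gives the cis-3-hydroxyflavanone dimethyl acetal F2. Here the iodane enters anti to the 2-aryl group and is displaced with inversion by the hemiketal oxygen, so the new C3–O bond lies cis to the aryl. The aqueous HCl/MeOH of step 16 hydrolyses the acetal together with the MOM groups and gives 24.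

Step 10 (Diels–Alder). The exo:endo ratio and the enantioselectivity both depend on the ligand, and only the exo adduct is useful. The fallback sets out from 8 and 15 and comes back at 16. The cycloaddition is run thermally without catalyst (toluene, BHT, 160 °C, sealed tube) to give the racemic all-trans adduct F3 beside its endo isomer. After silica separation of the diastereomers, the enantiomers are resolved by preparative HPLC on a cellulose tris(3,5-dimethylphenylcarbamate) phase to give 16.

Step 16 (global deprotection). Six acetals must go without C2/C3 epimerisation of the cis-flavanonol and without acid-induced addition of the ortho phenol to the ring alkene. The fallback sets out from 17 and 21 and comes back at 24. The MOM groups are removed before the cis-flavanonol exists, and the chromone oxygens are switched to fluoride-labile silyl ethers. Boronate 17 with HCl/MeOH at rt gives the pentaphenol boronate F4. Chromone 21 with HCl/MeOH gives 3,7-dihydroxychromone F5, which TBSCl/imidazole/DMF converts to 3,7-bis(tert-butyldimethylsilyloxy)chromone F6. The step 15 coupling of F4 with F6 gives the cis-3,7-bis(silyloxy)flavanone F7. HF·pyridine in THF/pyridine at 0 °C then releases 24 without mineral acid.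

**Further compounds**

F1 | step 15 | [(1R,2R,6S)-6-[2,4-bis(methoxymethoxy)phenyl]-2-{4-(methoxymethoxy)-3-[(2R)-7-(methoxymethoxy)-4-oxo-3,4-dihydro-2H-chromen-2-yl]phenyl}-4-methylcyclohex-3-en-1-yl][2-hydroxy-4-(methoxymethoxy)phenyl]methanone | CC1=C[C@@H](c2ccc(OCOC)c([C@@H]3Oc4cc(OCOC)ccc4C(=O)C3)c2)[C@H](C(=O)c2ccc(OCOC)cc2O)[C@@H](c2ccc(OCOC)cc2OCOC)C1
F2 | step 15 | [(1R,2R,6S)-6-[2,4-bis(methoxymethoxy)phenyl]-2-{3-[(2S,3R)-3-hydroxy-4,4-dimethoxy-7-(methoxymethoxy)-3,4-dihydro-2H-chromen-2-yl]-4-(methoxymethoxy)phenyl}-4-methylcyclohex-3-en-1-yl][2-hydroxy-4-(methoxymethoxy)phenyl]methanone | CC1=C[C@@H](c2ccc(OCOC)c([C@@H]3Oc4cc(OCOC)ccc4C(OC)(OC)[C@@H]3O)c2)[C@H](C(=O)c2ccc(OCOC)cc2O)[C@@H](c2ccc(OCOC)cc2OCOC)C1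
F3 | step 10 | racemic [(1R*,2R*,6S*)-2-[3-bromo-4-(methoxymethoxy)phenyl]-6-[2,4-bis(methoxymethoxy)phenyl]-4-methylcyclohex-3-en-1-yl][2-hydroxy-4-(methoxymethoxy)phenyl]methanone (relative configuration shown, both enantiomers) | CC1=C[C@@H](c2ccc(OCOC)c(Br)c2)[C@H](C(=O)c2ccc(OCOC)cc2O)[C@@H](c2ccc(OCOC)cc2OCOC)C1
F4 | step 16 | [(1R,2R,6S)-6-(2,4-dihydroxyphenyl)-2-[4-hydroxy-3-(4,4,5,5-tetramethyl-1,3,2-dioxaborolan-2-yl)phenyl]-4-methylcyclohex-3-en-1-yl](2,4-dihydroxyphenyl)methanone | CC1=C[C@@H](c2ccc(O)c(B3OC(C)(C)C(C)(C)O3)c2)[C@H](C(=O)c2ccc(O)cc2O)[C@@H](c2ccc(O)cc2O)C1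
F5 | step 16 | 3,7-dihydroxy-4H-chromen-4-one | O=c1c(O)coc2cc(O)ccc12
F6 | step 16 | 3,7-bis(tert-butyldimethylsilyloxy)-4H-chromen-4-one | O=c1c(O[Si](C)(C)C(C)(C)C)coc2cc(O[Si](C)(C)C(C)(C)C)ccc12
F7 | step 16 | [(1R,2R,6S)-2-{3-[(2S,3R)-3,7-bis(tert-butyldimethylsilyloxy)-4-oxo-3,4-dihydro-2H-chromen-2-yl]-4-hydroxyphenyl}-6-(2,4-dihydroxyphenyl)-4-methylcyclohex-3-en-1-yl](2,4-dihydroxyphenyl)methanone | CC1=C[C@@H](c2ccc(O)c([C@@H]3Oc4cc(O[Si](C)(C)C(C)(C)C)ccc4C(=O)[C@@H]3O[Si](C)(C)C(C)(C)C)c2)[C@H](C(=O)c2ccc(O)cc2O)[C@@H](c2ccc(O)cc2O)C1
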